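**Strategy.** The depside is cut at the aryl–oxygen bond between C4 of ring B and the ester oxygen, not at the acyl–oxygen bond. C4 lies para to the C1 methyl ester and between the C3 and C5 methyls, so ring B is turned into the electrophile as an aryl(2,4,6-trimethoxyphenyl)iodonium tosylate, and ring A enters as a carboxylate whose carbonyl (between C2' methyl and C6' oxygen) is never attacked. One ligand coupling on iodine makes the C4–O bond and the whole skeleton. The precursors are a bis-MOM acid from atraric acid and the iodonium salt from 2,4,5-trimethylphenol; BCl3 then frees all three phenols. The target has no stereocentre.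

Key step: step 8

Remark on the chemistry: unprimed ring A locants follow acid 11 (C1 carboxyl, C2 and C4 oxygen, C3 and C6 methyl, C5 chlorine); C1 to C6 of 11 correspond to C1', C6', C5', C4', C3' and C2' of the depside. Step 1 is assumed to be run in an autoclave, and the three starting materials are taken as commercial.

**Step 1**
Reactants: 1 2,4,5-trimethylphenol
Product: 2 2-hydroxy-3,5,6-trimethylbenzoic acid
Conditions: NaOH (1 equiv), H2O, then dried to the sodium phenoxide; CO2 (50 bar), 150 °C; aq. HCl
Reagents that add atoms: carbon dioxide, O=C=O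
Why: Kolbe–Schmitt carboxylation of the dry sodium phenoxide should deliver CO2 to the only free ortho carbon, because the para position carries a methyl group, as is known for thymol-type phenols whose free ortho position is next to a ring methyl.

**Step 2**
Reactants: 2 2-hydroxy-3,5,6-trimethylbenzoic acid
Product: 3 methyl 2-methoxy-3,5,6-trimethylbenzoate
Conditions: MeI (excess), K2CO3, DMF, 50 °C
Reagents that add atoms: iodomethane, CI
Why: Double Williamson-type O-methylation (SN2 at MeI) of the carboxylate and the phenoxide avoids any addition to the hindered carboxyl carbon that a Fischer esterification would need.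

**Step 3**
Reactants: 3 methyl 2-methoxy-3,5,6-trimethylbenzoate
Product: 4 methyl 4-iodo-2-methoxy-3,5,6-trimethylbenzoate
Conditions: NIS, TfOH (cat.), MeCN, 0 °C to rt
Reagents that add atoms: N-iodosuccinimide, O=C1CCC(=O)N1I
Why: Electrophilic aromatic iodination with acid-activated NIS should take place at C4, the only ring C–H, which is activated by the C3 and C5 methyls and only weakly deactivated by the ester that its two ortho substituents twist out of conjugation.

**Step 4**
Reactants: 4 methyl 4-iodo-2-methoxy-3,5,6-trimethylbenzoate; 5 1,3,5-trimethoxybenzene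
Product: 7 (3-methoxy-4-methoxycarbonyl-2,5,6-trimethylphenyl)(2,4,6-trimethoxyphenyl)iodonium tosylate, via ring B hydroxy(tosyloxy)iodane 6 (not isolated)
Conditions: mCPBA, TsOH·H2O, MeCN, 77 °C; then 5, 77 °C to rt; Et2O trituration
Reagents that add atoms: p-toluenesulfonic acid monohydrate, Cc1ccc(S(=O)(=O)O)cc1.O; mCPBA, O=C(OO)c1cccc(Cl)c1
Why: The peracid oxidises the aryl iodide in the presence of TsOH to the trivalent hydroxy(tosyloxy)iodane 6, which the very electron-rich arene 5 attacks at iodine in an electrophilic aromatic substitution with loss of water (one-pot synthesis of aryl(trimethoxyphenyl)iodonium tosylates, known for mesityl-type iodides); 5 is added only after the peracid is consumed, and the peracid oxygen is carried only by 6.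

**Step 5**
Reactants: 8 methyl 2,4-dihydroxy-3,6-dimethylbenzoate (atraric acid)
Product: 9 methyl 5-chloro-2,4-dihydroxy-3,6-dimethylbenzoate
Conditions: SO2Cl2 (1.05 equiv), CH2Cl2, 0 °C to rt
Reagents that add atoms: sulfuryl chloride, O=S(=O)(Cl)Cl
Why: Electrophilic aromatic chlorination should occur at C5, the only ring C–H, which is ortho to the C4 hydroxyl and para to the C2 hydroxyl, and one equivalent of SO2Cl2 at 0 °C avoids dearomatising over-chlorination.

**Step 6**
Reactants: 9 methyl 5-chloro-2,4-dihydroxy-3,6-dimethylbenzoate
Product: 10 methyl 5-chloro-2,4-bis(methoxymethoxy)-3,6-dimethylbenzoate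
Conditions: NaH (2.5 equiv), DMF, 0 °C; MOMCl (2.5 equiv), 0 °C to rt
Reagents that add atoms: chloromethyl methyl ether, COCCl
Why: Williamson-type alkylation of both sodium phenoxides with the small and very reactive MOMCl should go to completion even though each oxygen has two ortho neighbours, NaH being used because the C2 hydroxyl is hydrogen-bonded to the ester.

**Step 7**
Reactants: 10 methyl 5-chloro-2,4-bis(methoxymethoxy)-3,6-dimethylbenzoate
Product: 11 5-chloro-2,4-bis(methoxymethoxy)-3,6-dimethylbenzoic acid
Conditions: KOH, DMSO/H2O, 90 °C; cold aq. KHSO4 to pH 3–4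
Reagents that add atoms: potassium hydroxide, [K+].[OH-]
Why: Saponification of a doubly ortho-substituted methyl benzoate needs the poorly solvated hydroxide of aqueous DMSO at 90 °C, conditions under which MOM acetals and the chloride on this electron-rich ring are inert, and cold buffered acidification frees the acid without acetal loss or decarboxylation.

**Step 8**
Reactants: 11 5-chloro-2,4-bis(methoxymethoxy)-3,6-dimethylbenzoic acid; 7 (3-methoxy-4-methoxycarbonyl-2,5,6-trimethylphenyl)(2,4,6-trimethoxyphenyl)iodonium tosylate
Product: 13 methyl 4-{[5-chloro-2,4-bis(methoxymethoxy)-3,6-dimethylbenzoyl]oxy}-2-methoxy-3,5,6-trimethylbenzoate (protected depside), via diaryliodanyl carboxylate 12 (not isolated)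
Conditions: tBuOK (1.0 equiv), toluene, rt; then 7, 110 °C
Reagents that add atoms: none
Why: The potassium carboxylate of 11 displaces tosylate on the trivalent iodine of 7 and gives the T-shaped λ3-iodane 12, from which ligand coupling between the carboxylate oxygen and the ipso carbon C4 of ring B forms the depside C4–O bond while iodine falls to the monovalent state and leaves as 2-iodo-1,3,5-trimethoxybenzene. The closest known reaction type is the metal-free O-arylation of carboxylic acids with diaryliodonium salts, which is documented for doubly ortho-substituted aryl groups and for hindered acids. No ring is closed and no stereocentre is made. The selectivity needed is transfer of the ring B aryl and not of the trimethoxyphenyl group: ring B is the more electron-poor ligand (C1 ester para to iodine) and its C3 and C5 methyls favour the position on iodine from which coupling takes place, whereas the electron-rich trimethoxyphenyl ipso carbon resists attack by the carboxylate. Neither aryl group has a hydrogen ortho to iodine, so aryne formation is excluded, and one equivalent of base leaves the methyl ester and the MOM acetals untouched. Because the nucleophile is the carboxylate oxygen, no tetrahedral intermediate is needed at the ring A carbonyl between C2' methyl and C6' OMOM, which is where a classical esterification of two hexasubstituted rings is weakest.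

**Step 9**
Reactants: 13 methyl 4-{[5-chloro-2,4-bis(methoxymethoxy)-3,6-dimethylbenzoyl]oxy}-2-methoxy-3,5,6-trimethylbenzoate
Product: 14 methyl 4-[(5-chloro-2,4-dihydroxy-3,6-dimethylbenzoyl)oxy]-2-hydroxy-3,5,6-trimethylbenzoate (target)
Conditions: BCl3 (6 equiv), CH2Cl2, −78 to 0 °C; then H2O
Reagents that add atoms: none
Why: BCl3 cleaves the two aryl MOM acetals at low temperature and, on warming to 0 °C, removes the C2 methyl ether of ring B through a six-membered boron chelate with the C1 ester carbonyl (chelation-directed O-demethylation), while the methyl ester, the hindered depside ester and the aryl chloride are not attacked under these conditions.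

**Compound list**
1 | 2,4,5-trimethylphenol | Cc1cc(C)c(O)cc1C | starting material
2 | 2-hydroxy-3,5,6-trimethylbenzoic acid | OC(=O)c1c(C)c(C)cc(C)c1O | intermediate
3 | methyl 2-methoxy-3,5,6-trimethylbenzoate | COC(=O)c1c(C)c(C)cc(C)c1OC | intermediate
4 | methyl 4-iodo-2-methoxy-3,5,6-trimethylbenzoate | COC(=O)c1c(C)c(C)c(I)c(C)c1OC | intermediate
5 | 1,3,5-trimethoxybenzene | COc1cc(OC)cc(OC)c1 | starting material
6 | methyl 4-[hydroxy(tosyloxy)-λ3-iodanyl]-2-methoxy-3,5,6-trimethylbenzoate (not isolated) | COC(=O)c1c(C)c(C)c(I(O)OS(=O)(=O)c2ccc(C)cc2)c(C)c1OC | intermediate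
7 | (3-methoxy-4-methoxycarbonyl-2,5,6-trimethylphenyl)(2,4,6-trimethoxyphenyl)iodonium tosylate | COC(=O)c1c(C)c(C)c([I+]c2c(OC)cc(OC)cc2OC)c(C)c1OC.Cc1ccc(S(=O)(=O)[O-])cc1 | intermediate
8 | methyl 2,4-dihydroxy-3,6-dimethylbenzoate (atraric acid) | COC(=O)c1c(C)cc(O)c(C)c1O | starting material
9 | methyl 5-chloro-2,4-dihydroxy-3,6-dimethylbenzoate | COC(=O)c1c(C)c(Cl)c(O)c(C)c1O | intermediate
10 | methyl 5-chloro-2,4-bis(methoxymethoxy)-3,6-dimethylbenzoate | COC(=O)c1c(C)c(Cl)c(OCOC)c(C)c1OCOC | intermediate
11 | 5-chloro-2,4-bis(methoxymethoxy)-3,6-dimethylbenzoic acid | O=C(O)c1c(C)c(Cl)c(OCOC)c(C)c1OCOC | intermediate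
12 | [3-methoxy-4-(methoxycarbonyl)-2,5,6-trimethylphenyl](2,4,6-trimethoxyphenyl)-λ3-iodanyl 5-chloro-2,4-bis(methoxymethoxy)-3,6-dimethylbenzoate (not isolated) | COC(=O)c1c(C)c(C)c(I(OC(=O)c2c(C)c(Cl)c(OCOC)c(C)c2OCOC)c2c(OC)cc(OC)cc2OC)c(C)c1OC | intermediate
13 | methyl 4-{[5-chloro-2,4-bis(methoxymethoxy)-3,6-dimethylbenzoyl]oxy}-2-methoxy-3,5,6-trimethylbenzoate | COC(=O)c1c(C)c(C)c(OC(=O)c2c(C)c(Cl)c(OCOC)c(C)c2OCOC)c(C)c1OC | intermediate
14 | methyl 4-[(5-chloro-2,4-dihydroxy-3,6-dimethylbenzoyl)oxy]-2-hydroxy-3,5,6-trimethylbenzoate | COC(=O)c1c(C)c(C)c(OC(=O)c2c(C)c(Cl)c(O)c(C)c2O)c(C)c1O | target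

Total step count: 9. Longest linear sequence: 6 steps (steps 1, 2, 3, 4, 8 and 9 from 2,4,5-trimethylphenol); the ring A branch (steps 5, 6, 7) joins at step 8.

**Steps most likely to fail**

Step 8. Ligand coupling joins a carbon flanked by two methyls to a carboxylate that is itself doubly ortho-substituted, so it may be slow. Transfer of the trimethoxyphenyl group or thermal breakdown of the salt could then compete. The fallback forms the acyl–oxygen bond by classical acylation and sets out from iodide 4 and acid 11. Palladium-catalysed hydroxylation of 4 (Pd2(dba)3, tBuXPhos, KOH, dioxane/H2O, 100 °C) should give the phenol methyl 4-hydroxy-2-methoxy-3,5,6-trimethylbenzoate F1; the doubly ortho-substituted ester should survive the aqueous base. Acid 11 is converted under neutral conditions with 1-chloro-N,N,2-trimethylprop-1-en-1-amine in CH2Cl2 into 5-chloro-2,4-bis(methoxymethoxy)-3,6-dimethylbenzoyl chloride F2, which keeps the MOM acetals intact. The sodium phenoxide of F1 (NaH, THF, 0 °C to reflux) is then acylated by F2, which reacts through an acylium-like pathway, and the route is rejoined at 13. This union is expected to be slower than the key step but is the established way of making depsides.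

Step 4. The peracid may oxidise the doubly ortho-substituted iodide incompletely, or residual peracid may oxidise trimethoxybenzene, so that little iodonium salt separates. The fallback isolates the iodane and arylates it without strong acid, setting out from 4. NaBO3·4H2O in AcOH at 45 °C should give the isolable methyl 4-(diacetoxy-λ3-iodanyl)-2-methoxy-3,5,6-trimethylbenzoate F3. Condensation of F3 with 5 in 2,2,2-trifluoroethanol at rt should give (3-methoxy-4-methoxycarbonyl-2,5,6-trimethylphenyl)(2,4,6-trimethoxyphenyl)iodonium acetate F4. Exchange of acetate for tosylate with TsOH·H2O in MeCN and precipitation with Et2O rejoins the route at 7.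

Step 9. The Lewis acid may cleave the acetals quickly but the chelated methyl ether slowly, so that forcing the reaction begins to cleave the depside or the methyl ester. The fallback separates the two deprotections and sets out from 13. Hydrolysis of the two acetals with 3 M HCl in THF at 40 °C, which hindered aryl esters tolerate, should give methyl 4-[(5-chloro-2,4-dihydroxy-3,6-dimethylbenzoyl)oxy]-2-methoxy-3,5,6-trimethylbenzoate F5. Chelation-assisted nucleophilic demethylation with MgI2·OEt2 in toluene at 60–80 °C, in which iodide removes the methyl of the ether held in a magnesium chelate with the C1 ester, then rejoins the route at 14.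

**Further compounds**
F1 | step 8 | methyl 4-hydroxy-2-methoxy-3,5,6-trimethylbenzoate | COC(=O)c1c(C)c(C)c(O)c(C)c1OC
F2 | step 8 | 5-chloro-2,4-bis(methoxymethoxy)-3,6-dimethylbenzoyl chloride | O=C(Cl)c1c(C)c(Cl)c(OCOC)c(C)c1OCOC
F3 | step 4 | methyl 4-(diacetoxy-λ3-iodanyl)-2-methoxy-3,5,6-trimethylbenzoate | COC(=O)c1c(C)c(C)c(I(OC(C)=O)OC(C)=O)c(C)c1OC
F4 | step 4 | (3-methoxy-4-methoxycarbonyl-2,5,6-trimethylphenyl)(2,4,6-trimethoxyphenyl)iodonium acetate | COC(=O)c1c(C)c(C)c([I+]c2c(OC)cc(OC)cc2OC)c(C)c1OC.CC(=O)[O-]
F5 | step 9 | methyl 4-[(5-chloro-2,4-dihydroxy-3,6-dimethylbenzoyl)oxy]-2-methoxy-3,5,6-trimethylbenzoate | COC(=O)c1c(C)c(C)c(OC(=O)c2c(C)c(Cl)c(O)c(C)c2O)c(C)c1OC
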